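**Retrosynthetic overview**
- The plan rests on the fusion bond C1–C5, shared by five-membered ring A (C1–C5) and seven-membered ring B (C5–C10, C1). It lies between the C4 and C6 oxygens (1,3 through C5) and the C9 oxygen (β to C1), and is read as the E alkene of an open farnesane chain.
- Late stage: the O6 vanillate, the C8 methylidene and the 9α-hydroxyl all derive from a trans-fused 6-benzyloxy-4-hydroxy-hydroazulen-9-one.
- Key disconnection: C4–C5 and C1–C10 are cut together, giving an acyclic (S,E)-6-benzyloxy C4-keto C9-enol silane. In the forward sense ring A closes first (Prins) and ring B second (cation capture), in one flask.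
- The chain comes from an (E)-alkenyl iodide (C1–C5, with C4 as a Weinreb amide) and a ketal aldehyde (C6–C10). C6 is set by CBS reduction, and the C4 ketone is released only after the C9 enol silane is in place.

Key step: step 13

Remark: locants are daucane locants (C1 quaternary with methyl, C4 isopropyl carbinol, C5 fusion CH, C6 ester carbinol, C8 methylidene carbon, C9 free carbinol). β is the face of the C1 methyl, α the face of H5. The target is 1R,4R,5S,6S,9S (1β-CH3, 4β-OH, 5α-H, 6α-O-acyl, 9α-OH).
Assumption: hydride should reach C9 of the α-methylene ketone from the α face, because the axial C1 methyl screens the β face. A 9β-alcohol is therefore planned and inverted.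
Remark: metal alkoxides and tetrahedral adducts that are only protonated on aqueous work-up are not numbered.

Step 1
Reactants: 1 pent-4-yn-1-ol
Product: 3 (E)-5-iodo-4-methylpent-4-en-1-ol, via alkenylalane 2 (not isolated)
Conditions: Me3Al (3 equiv), Cp2ZrCl2 (0.25 equiv), CH2Cl2, 0 °C to rt; then I2, THF, −30 to 0 °C
Reagents that add atoms: trimethylaluminium C[Al](C)C; iodine II
Why: Negishi zirconium-catalysed carboalumination adds methyl and aluminium syn across the alkyne with the metal at the terminus, and iodinolysis with retention fixes the E geometry of the future C1=C5 alkene.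

Step 2
Reactants: 3 (E)-5-iodo-4-methylpent-4-en-1-ol
Product: 4 (E)-5-iodo-4-methylpent-4-enoic acid
Conditions: TEMPO (0.2 equiv), PhI(OAc)2 (2.2 equiv), MeCN/H2O 1:1, rt
Reagents that add atoms: water O
Why: The TEMPO/PhI(OAc)2 oxidation takes the primary alcohol through the aldehyde hydrate to the acid (future C4) and leaves the alkenyl iodide untouched.

Step 3
Reactants: 4 (E)-5-iodo-4-methylpent-4-enoic acid
Product: 6 (E)-5-iodo-N-methoxy-N,4-dimethylpent-4-enamide, via acyl imidazole 5 (not isolated)
Conditions: CDI, CH2Cl2, rt; then MeNH(OMe)·HCl, rt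
Reagents that add atoms: N,O-dimethylhydroxylamine hydrochloride CNOC.Cl; 1,1'-carbonyldiimidazole O=C(n1ccnc1)n1ccnc1 (kept only in 5)
Why: Weinreb amide formation through the acyl imidazole keeps C4 at the acid level, so that no second enolisable ketone is present when the C9 enol silane is made.

Step 4
Reactants: 7 methyl levulinate
Product: 8 methyl 3-(2-methyl-1,3-dioxolan-2-yl)propanoate
Conditions: ethylene glycol, p-TsOH (cat.), toluene, Dean–Stark, reflux
Reagents that add atoms: ethylene glycol OCCO
Why: Acid-catalysed ketalisation with azeotropic removal of water masks the future C9 ketone through the coupling, reduction and benzylation steps.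

Step 5
Reactants: 8 methyl 3-(2-methyl-1,3-dioxolan-2-yl)propanoate
Product: 9 3-(2-methyl-1,3-dioxolan-2-yl)propanal
Conditions: DIBAL-H (1.05 equiv), CH2Cl2, −78 °C; aq. Rochelle salt
Reagents that add atoms: none
Why: Partial ester reduction with DIBAL-H stops at the aldehyde (future C6), because the aluminium hemiacetal survives at −78 °C until work-up.

Step 6
Reactants: 6 (E)-5-iodo-N-methoxy-N,4-dimethylpent-4-enamide; 9 3-(2-methyl-1,3-dioxolan-2-yl)propanal
Product: 10 (E)-6-hydroxy-N-methoxy-N,4-dimethyl-8-(2-methyl-1,3-dioxolan-2-yl)oct-4-enamide (racemic carbinol)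
Conditions: CrCl2 (4 equiv), NiCl2 (0.01 equiv), DMF, rt
Reagents that add atoms: none
Why: The Nozaki–Hiyama–Kishi coupling forms C5–C6 with retention of the alkene geometry and tolerates the Weinreb amide and the ketal, and the racemic carbinol is erased in the next step.

Step 7
Reactants: 10 racemic allylic alcohol
Product: 11 (E)-N-methoxy-N,4-dimethyl-8-(2-methyl-1,3-dioxolan-2-yl)-6-oxooct-4-enamide
Conditions: MnO2 (20 equiv), CH2Cl2, rt
Reagents that add atoms: none
Why: MnO2 oxidation is selective for the allylic alcohol and gives the E enone under neutral conditions.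

Step 8
Reactants: 11 enone
Product: 12 (S,E)-6-hydroxy-N-methoxy-N,4-dimethyl-8-(2-methyl-1,3-dioxolan-2-yl)oct-4-enamide
Conditions: (R)-2-methyl-CBS-oxazaborolidine (0.2 equiv), catecholborane (1.8 equiv), toluene, −78 °C
Reagents that add atoms: none
Why: In the Corey–Bakshi–Shibata reduction the alkenyl branch acts as the large and the CH2CH2 branch as the small substituent, so the (R)-catalyst should give the (S)-carbinol that sets C6, while catecholborane at −78 °C spares the amide.

Step 9
Reactants: 12 (S)-allylic alcohol
Product: 13 (S,E)-6-benzyloxy-N-methoxy-N,4-dimethyl-8-(2-methyl-1,3-dioxolan-2-yl)oct-4-enamide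
Conditions: NaH, BnBr, Bu4NI (cat.), THF/DMF, 0 °C to rt
Reagents that add atoms: benzyl bromide BrCc1ccccc1
Why: Williamson etherification installs a Lewis-basic, acid-stable ether at O6 without touching the C6–O bond, so the configuration is kept.

Step 10
Reactants: 13 benzyl ether ketal
Product: 14 (S,E)-6-benzyloxy-N-methoxy-N,4-dimethyl-9-oxodec-4-enamide
Conditions: AcOH/THF/H2O 3:1:1, 45 °C
Reagents that add atoms: water O
Why: Mild acid hydrolysis of the dioxolane frees the C9 methyl ketone under conditions too weak to ionise the allylic benzyl ether.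

Step 11
Reactants: 14 methyl ketone
Product: 16 (S,E)-6-benzyloxy-9-(tert-butyldimethylsilyloxy)-N-methoxy-N,4-dimethyldeca-4,9-dienamide, via lithium enolate 15 (not isolated)
Conditions: LDA (1.05 equiv), THF, −78 °C, slow addition of 14; TBSOTf (1.2 equiv), −78 °C; Et3N, pH 7 buffer
Reagents that add atoms: tert-butyldimethylsilyl triflate CC(C)(C)[Si](C)(C)OS(=O)(=O)C(F)(F)F; lithium diisopropylamide CC(C)[N-]C(C)C.[Li+] (kept only in 15)
Why: Kinetic enolisation removes a proton from the C10 methyl group of the only ketone present (the amide α-protons are far less acidic), and O-silylation traps the terminal enol silane.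

Step 12
Reactants: 16 enol silane Weinreb amide
Product: 17 (S,E)-8-benzyloxy-11-(tert-butyldimethylsilyloxy)-2,6-dimethyldodeca-6,11-dien-3-one
Conditions: iPrMgCl (2.5 equiv), THF, 0 °C to rt; pH 7 phosphate buffer, 0 °C
Reagents that add atoms: isopropylmagnesium chloride CC(C)[Mg]Cl
Why: Grignard addition to the Weinreb amide stops at the chelated adduct and releases the C4 isopropyl ketone only on buffered work-up, and the silyl enol ether is inert to the reagent.

Step 13
Reactants: 17 (S,E)-8-benzyloxy-11-(tert-butyldimethylsilyloxy)-2,6-dimethyldodeca-6,11-dien-3-one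
Product: 19 trans-fused (1R,4R,5S,6S)-6-benzyloxy-4-hydroxy-4-isopropyl-1-methylbicyclo[5.3.0]decan-9-one, via cyclopentyl cation 18 (not isolated)
Conditions: MeAlCl2 (2.5 equiv, 1 M in hexanes), CH2Cl2 (0.005 M), −78 to −40 °C; Et3N/MeOH, aq. Rochelle salt
Reagents that add atoms: methylaluminium dichloride C[Al](Cl)Cl (kept only in 18)
Why: Proposed new method: two equivalents of MeAlCl2 should convert the C4 ketone into a cationic MeClAl chelate (counter-ion MeAlCl3) that also binds the C6 benzyloxy oxygen, after which C5 of the E alkene attacks C4, the tertiary C1 cation 18 is captured by C10 of the enol silane, and chloride removes the silyl group to give the C9 ketone. The closest known reaction types are the alkylaluminium-halide-initiated Prins cyclisation of γ,δ-unsaturated ketones (same bond, same cyclopentyl cation), chelate-controlled Mukaiyama additions run with MeAlCl2 on β-benzyloxy carbonyl compounds, and cation–olefin polycyclisations terminated by a silyl enol ether, and only their union in one cascade is new. Ring A closes 5-endo-trig at the alkene and exo at the carbonyl (O4 stays outside the ring), and ring B closes 7-endo-trig at the enol silane onto the ring A cation. For C5, allylic 1,3-strain against the C1 methyl holds H6 in the alkene plane, so that O6 and C7 lie on opposite faces and the chelate delivers C4 to the O6 face; for C4, the same chelate, reinforced by the isopropyl group avoiding the C6 chain, places O4 cis to C6 on ring A; for C1, C10 hangs from C7 on the other face and adds anti, which turns the E geometry into the trans fusion (1β-CH3, 5α-H). The step needs the alkene rather than the enol silane to attack the ketone: a direct aldol closure would need a ten-membered ring, the isopropyl ketone is hindered, high dilution suppresses the bimolecular aldol, and MeAlCl2 destroys stray protons as methane before they can cleave the enol silane. The inductive pull of O6 should also slow the 1,2-hydride shift from C5 that normally follows such Prins closures.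

Step 14
Reactants: 19 benzyloxy hydroazulenone
Product: 20 (1R,4R,5S,6S)-4,6-dihydroxy-4-isopropyl-1-methylbicyclo[5.3.0]decan-9-one
Conditions: H2 (1 atm), Pd/C (10 wt %), EtOAc, rt
Reagents that add atoms: none
Why: Catalytic hydrogenolysis removes the benzyl ether at the only stage that carries no alkene, and leaves the ketone and the tertiary alcohol intact.

Step 15
Reactants: 21 vanillic acid
Product: 23 4-(tert-butyldimethylsilyloxy)-3-methoxybenzoic acid, via bis-silyl derivative 22 (not isolated)
Conditions: TBSCl (2.4 equiv), imidazole (5 equiv), DMF, rt; then AcOH/THF/H2O, rt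
Reagents that add atoms: tert-butyldimethylsilyl chloride CC(C)(C)[Si](C)(C)Cl
Why: Exhaustive silylation followed by selective hydrolysis of the much more labile silyl ester masks the phenol, which would otherwise interfere in the esterification and the Mitsunobu step.

Step 16
Reactants: 20 diol ketone; 23 4-(tert-butyldimethylsilyloxy)-3-methoxybenzoic acid
Product: 24 6-O-[4-(tert-butyldimethylsilyloxy)-3-methoxybenzoyl] derivative of 20
Conditions: EDC·HCl (1.5 equiv), DMAP (1 equiv), CH2Cl2, rt
Reagents that add atoms: none
Why: Steglich esterification acylates the only secondary hydroxyl (the tertiary C4 hydroxyl is inert) and drains any transannular O6/C9 hemiketal through the open hydroxy ketone, and it is placed before methylenation so that the sensitive enone never meets DMAP.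

Step 17
Reactants: 24 keto ester
Product: 28 8-methylidene-9-ketone (α-methylene ketone of 24), via lithium enolate 25 (not isolated), via Mannich base 26 (not isolated), via ammonium iodide 27 (not isolated)
Conditions: LiHMDS (2.2 equiv), THF, −78 °C; Me2N=CH2 I (2 equiv), −78 to 0 °C; crude, MeI, CH2Cl2, rt; then sat. aq. NaHCO3/CH2Cl2, rt
Reagents that add atoms: Eschenmoser's salt C[N+](C)=C.[I-]; iodomethane CI (kept only in 27); lithium hexamethyldisilazide [Li]N([Si](C)(C)C)[Si](C)(C)C (kept only in 25)
Why: Kinetic enolisation takes place at C8 because the C10 protons are neopentyl next to quaternary C1, and the Mannich reaction with Eschenmoser's salt followed by quaternisation and Hofmann-type elimination gives the exocyclic enone under only bicarbonate basicity.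

Step 18
Reactants: 28 α-methylene ketone
Product: 29 (9R)-9β-allylic alcohol
Conditions: NaBH4, CeCl3·7H2O, MeOH, −78 to −40 °C
Reagents that add atoms: none
Why: The Luche reduction is 1,2-selective, and in the cycloheptene-like chair of the planar C7–C10 enone segment the axial C1 methyl screens the β face, so hydride should add from the α face and give the 9β-alcohol.

Step 19
Reactants: 29 9β-allylic alcohol
Product: 30 (9S)-9α-(4-nitrobenzoate)
Conditions: 4-nitrobenzoic acid, PPh3, DIAD, THF, 0 °C to rt
Reagents that add atoms: 4-nitrobenzoic acid O=C(O)c1ccc([N+](=O)[O-])cc1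
Why: Mitsunobu inversion displaces the activated pseudo-axial 9β-oxygen by SN2 attack from the open α face, which sets the 9S centre while the tertiary hydroxyl and the silylated phenol stay inert.

Step 20
Reactants: 30 9α-(4-nitrobenzoate)
Product: 31 target CNP0330487.1
Conditions: K2CO3 (2 equiv), MeOH, 0 °C to rt; aq. NH4Cl
Reagents that add atoms: none
Why: Carbonate methanolysis cleaves the activated 4-nitrobenzoate and the base-labile aryl silyl ether para to an ester, and the phenoxide thus formed deactivates the hindered C6 vanillate toward transesterification.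

**Compound list**
1 | pent-4-yn-1-ol | C#CCCCO | starting material
2 | (E)-alkenylalane, O-dimethylaluminium alkoxide | C[Al](C)OCCC/C(C)=C/[Al](C)C | intermediate
3 | (E)-5-iodo-4-methylpent-4-en-1-ol | OCCC/C(C)=C/I | intermediate
4 | (E)-5-iodo-4-methylpent-4-enoic acid | OC(=O)CC/C(C)=C/I | intermediate
5 | (E)-1-(imidazol-1-yl)-5-iodo-4-methylpent-4-en-1-one | O=C(CC/C(C)=C/I)n1ccnc1 | intermediate
6 | (E)-5-iodo-N-methoxy-N,4-dimethylpent-4-enamide | CON(C)C(=O)CC/C(C)=C/I | intermediate
7 | methyl levulinate | COC(=O)CCC(C)=O | starting material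
8 | methyl 3-(2-methyl-1,3-dioxolan-2-yl)propanoate | COC(=O)CCC1(C)OCCO1 | intermediate
9 | 3-(2-methyl-1,3-dioxolan-2-yl)propanal | O=CCCC1(C)OCCO1 | intermediate
10 | racemic (E)-allylic alcohol | CON(C)C(=O)CC/C(C)=C/C(O)CCC1(C)OCCO1 | intermediate
11 | (E)-enone | CON(C)C(=O)CC/C(C)=C/C(=O)CCC1(C)OCCO1 | intermediate
12 | (S,E)-allylic alcohol | CON(C)C(=O)CC/C(C)=C/[C@@H](O)CCC1(C)OCCO1 | intermediate
13 | (S,E)-benzyl ether ketal | CON(C)C(=O)CC/C(C)=C/[C@@H](OCc1ccccc1)CCC2(C)OCCO2 | intermediate
14 | (S,E)-6-benzyloxy-N-methoxy-N,4-dimethyl-9-oxodec-4-enamide | CON(C)C(=O)CC/C(C)=C/[C@@H](OCc1ccccc1)CCC(C)=O | intermediate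
15 | terminal lithium enolate of 14 | CON(C)C(=O)CC/C(C)=C/[C@@H](OCc1ccccc1)CCC(=C)O[Li] | intermediate
16 | enol silane Weinreb amide | CON(C)C(=O)CC/C(C)=C/[C@@H](OCc1ccccc1)CCC(=C)O[Si](C)(C)C(C)(C)C | intermediate
17 | acyclic keto enol silane (key precursor) | CC(C)C(=O)CC/C(C)=C/[C@@H](OCc1ccccc1)CCC(=C)O[Si](C)(C)C(C)(C)C | intermediate
18 | ring A cyclopentyl C1 cation, C4 aluminium alkoxide | C=C(O[Si](C)(C)C(C)(C)C)CC[C@H](OCc1ccccc1)[C@@H]1[C+](C)CC[C@@]1(O[Al-](C)(Cl)Cl)C(C)C | intermediate
19 | trans-fused 6-benzyloxy-4-hydroxy-hydroazulen-9-one (key product) | O=C1CC[C@H](OCc3ccccc3)[C@@H]2[C@](C)(CC[C@@]2(O)C(C)C)C1 | intermediate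
20 | 4,6-dihydroxy-hydroazulen-9-one | O=C1CC[C@H](O)[C@@H]2[C@](C)(CC[C@@]2(O)C(C)C)C1 | intermediate
21 | vanillic acid | COc1cc(C(=O)O)ccc1O | starting material
22 | TBS 4-(TBS-oxy)-3-methoxybenzoate | COc1cc(C(=O)O[Si](C)(C)C(C)(C)C)ccc1O[Si](C)(C)C(C)(C)C | intermediate
23 | 4-(tert-butyldimethylsilyloxy)-3-methoxybenzoic acid | COc1cc(C(=O)O)ccc1O[Si](C)(C)C(C)(C)C | intermediate
24 | 6-O-(O-TBS-vanilloyl) 9-ketone | O=C1CC[C@H](OC(=O)c3ccc(O[Si](C)(C)C(C)(C)C)c(OC)c3)[C@@H]2[C@](C)(CC[C@@]2(O)C(C)C)C1 | intermediate
25 | C8=C9 lithium enolate, C4 lithium alkoxide | [Li]OC1=CC[C@H](OC(=O)c3ccc(O[Si](C)(C)C(C)(C)C)c(OC)c3)[C@@H]2[C@](C)(CC[C@@]2(O[Li])C(C)C)C1 | intermediate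
26 | 8-(dimethylaminomethyl) ketone (C8 epimers) | CN(C)CC1C[C@H](OC(=O)c3ccc(O[Si](C)(C)C(C)(C)C)c(OC)c3)[C@@H]2[C@](C)(CC[C@@]2(O)C(C)C)CC1=O | intermediate
27 | 8-(trimethylammoniomethyl) ketone iodide | C[N+](C)(C)CC1C[C@H](OC(=O)c3ccc(O[Si](C)(C)C(C)(C)C)c(OC)c3)[C@@H]2[C@](C)(CC[C@@]2(O)C(C)C)CC1=O.[I-] | intermediate
28 | 8-methylidene 9-ketone | C=C1C[C@H](OC(=O)c3ccc(O[Si](C)(C)C(C)(C)C)c(OC)c3)[C@@H]2[C@](C)(CC[C@@]2(O)C(C)C)CC1=O | intermediate
29 | 9β-allylic alcohol (9R) | C=C1C[C@H](OC(=O)c3ccc(O[Si](C)(C)C(C)(C)C)c(OC)c3)[C@@H]2[C@](C)(CC[C@@]2(O)C(C)C)C[C@H]1O | intermediate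
30 | 9α-(4-nitrobenzoate) (9S) | C=C1C[C@H](OC(=O)c3ccc(O[Si](C)(C)C(C)(C)C)c(OC)c3)[C@@H]2[C@](C)(CC[C@@]2(O)C(C)C)C[C@@H]1OC(=O)c4ccc([N+](=O)[O-])cc4 | intermediate
31 | CNP0330487.1 | C=C1C[C@H](OC(=O)c2ccc(O)c(OC)c2)[C@@H]2[C@](C)(CC[C@@]2(O)C(C)C)C[C@@H]1O | target

**Step count**
- Total steps: 20.
- Longest linear sequence: 17 (steps 1–3, 6–14, 16–20).

**Steps most likely to fail**

1. Step 13.
   - Risks:
     - The C1 cation may lose a proton or accept the C5 hydride before ring B closes.
     - The allylic benzyl ether may ionise.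
     - The enol silane may be cleaved.
     - A relaxed cation may be captured on the wrong face, which would erode the trans fusion.
   - Fallback: known chemistry only, with ring A built on a cyclopentanone and ring B closed by metathesis; it sets out from 1 and returns at 19.
     - Semihydrogenation of 1 (H2, Pd/CaCO3 poisoned with Pb(OAc)2, quinoline) gives pent-4-en-1-ol F1. Parikh–Doering oxidation then gives pent-4-enal F2 (C6–C9).
     - Copper-catalysed enantioselective conjugate addition of a vinylaluminium reagent to commercial 3-methylcyclopent-2-enone (Cu(OTf)2, chiral N-heterocyclic carbene ligand) sets C1. Trapping with Me3SiOTf gives the regiodefined 3-methyl-3-vinyl-1-(trimethylsilyloxy)cyclopentene F3.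
     - A Mukaiyama aldol reaction of F3 with F2 (BF3·OEt2, CH2Cl2, −78 °C) forms C5–C6 and gives the aldol F4. Isomers at C5 and C6 would have to be separated, and C5 can be re-equilibrated through the ketone.
     - Benzyl trichloroacetimidate with catalytic TfOH gives the benzyl ether F5.
     - The organocerium reagent from iPrMgCl and CeCl3 adds to C4 from the face opposite the C6 chain and the C1 methyl, giving the tertiary carbinol F6.
     - Ring-closing metathesis (second-generation Grubbs catalyst, CH2Cl2, reflux) closes ring B as the C9=C10 cycloheptene F7.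
     - Hydroboration–oxidation (9-BBN; H2O2, NaOH) places oxygen on C9, away from quaternary C1, giving the 9-alcohol F8. Dess–Martin oxidation returns to 19.

2. Step 17.
   - Risks:
     - Enolisation may turn toward C10.
     - The enolate or the C4 alkoxide may attack the neighbouring aryl ester, causing acyl migration.
     - The enone may isomerise or dimerise during the elimination.
   - Fallback: no metal enolate is used; it sets out from 24 and returns at 28. The neutral ketone is heated with paraformaldehyde and diisopropylammonium trifluoroacetate in THF. The enol should react with the iminium ion formed in situ, and the β-amino ketone should eliminate in the same flask, so no new isolated compound arises.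

3. Step 19.
   - Risks:
     - The carboxylate may attack C14 in an SN2′ sense.
     - Elimination to a diene may compete.
     - Activation of the hindered pseudo-axial alcohol may be slow.
   - Fallback: catalyst control replaces substrate control plus inversion; it sets out from 28 and returns at 31. A CBS reduction is run with the catalyst enantiomer that puts hydride on the β face ((R)-2-methyl-CBS-oxazaborolidine if the methylidene-bearing C8 acts as the large group; catecholborane, −78 °C). This should give the 9α-alcohol silyl ether F9 directly, and K2CO3 in MeOH then frees the phenol to give 31.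

**Further compounds**
F1 | step 13 | pent-4-en-1-ol | C=CCCCO
F2 | step 13 | pent-4-enal | C=CCCC=O
F3 | step 13 | 3-methyl-3-vinyl-1-(trimethylsilyloxy)cyclopentene, single enantiomer | C=C[C@@]1(C)CCC(O[Si](C)(C)C)=C1
F4 | step 13 | 2-(1-hydroxypent-4-enyl)-3-methyl-3-vinylcyclopentanone | C=CCC[C@H](O)[C@@H]1[C@](C)(CCC1=O)C=C
F5 | step 13 | 2-(1-benzyloxypent-4-enyl)-3-methyl-3-vinylcyclopentanone | C=CCC[C@H](OCc2ccccc2)[C@@H]1[C@](C)(CCC1=O)C=C
F6 | step 13 | 2-(1-benzyloxypent-4-enyl)-1-isopropyl-3-methyl-3-vinylcyclopentanol | C=CCC[C@H](OCc2ccccc2)[C@@H]1[C@](C)(CC[C@@]1(O)C(C)C)C=C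
F7 | step 13 | trans-fused 6-benzyloxy-4-hydroxy-hydroazul-9-ene | C=1CC[C@H](OCc3ccccc3)[C@@H]2[C@](C)(CC[C@@]2(O)C(C)C)C=1
F8 | step 13 | trans-fused 6-benzyloxy-hydroazulene-4,9-diol (C9 epimers) | OC1CC[C@H](OCc3ccccc3)[C@@H]2[C@](C)(CC[C@@]2(O)C(C)C)C1
F0 | step 17 | none | none
F9 | step 19 | 9α-allylic alcohol, phenol TBS ether | C=C1C[C@H](OC(=O)c3ccc(O[Si](C)(C)C(C)(C)C)c(OC)c3)[C@@H]2[C@](C)(CC[C@@]2(O)C(C)C)C[C@@H]1O
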